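**Retrosynthetic overview**
1. Target ⇒ remove the formyl group (Vilsmeier–Haack), then the isovaleryl group (Friedel–Crafts), giving a bornane-fused dihydroxybenzoxepine.
2. Oxepine C2–O and ArC–CH2 bonds ⇒ phloroglucinol + 6-endo-formylcamphor (reductive Friedel–Crafts alkylation, then reductive etherification; the seven-membered ring closes last).
3. Bornane C1–C7 bond ⇒ cation–enol acetate cyclisation of a trans-3,5-disubstituted dihydrocarvone enol acetate.
4. Key bond C6–CH2 ⇒ 1,4-addition of 2-lithio-1,3-dithiane (formyl anion equivalent) to (R)-carvone, joining two carbons that are both electrophilic in their native carbonyl compounds; the trans addition fixes the future C6-endo centre.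
5. Ring order: cyclohexene (carvone) → bicyclo[2.2.1]heptane → arene attached → oxepine.

Assumption: the terpene part is numbered as in bornane (C1 quaternary bridgehead with CH3, C2 the O-bearing carbon, C4 the CH bridgehead, C6 the carbon bearing the benzylic CH2, C7 the CMe2 bridge); compound numbers follow first use in the forward steps.

**Route**

Step 1
Reactants: 1 1,3-dithiane; 2 (R)-(−)-carvone
Product: 5 (3R,5R)-3-(1,3-dithian-2-yl)-2-methyl-5-(prop-1-en-2-yl)cyclohex-1-en-1-yl acetate, via 2-lithio-1,3-dithiane 3 (not isolated), via lithium enolate 4 (not isolated)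
Conditions: n-BuLi, THF, −30 °C; HMPA (2 equiv), −78 °C; then 2, −78 °C; then Ac2O, −78 → 0 °C
Reagents that add atoms: acetic anhydride, CC(=O)OC(C)=O
Why: Corey–Seebach dithiane anion used as a formyl anion equivalent in a Michael addition, where the HMPA-separated ion pair adds 1,4 under kinetic control and axially anti to the C5 isopropenyl group, so the new centre is trans (3R, the future C6-endo centre), and the regiodefined enolate is O-acetylated to the tetrasubstituted enol acetate.

Step 2
Reactants: 5 (3R,5R)-3-(1,3-dithian-2-yl)-2-methyl-5-(prop-1-en-2-yl)cyclohex-1-en-1-yl acetate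
Product: 6 (1R,4R,6R)-6-(1,3-dithian-2-yl)-1,7,7-trimethylbicyclo[2.2.1]heptan-2-one (6-endo-dithianyl camphor)
Conditions: BF3·OEt2 (0.5 equiv), water-saturated CH2Cl2, 0 °C → rt, high dilution
Reagents that add atoms: none
Why: Cation–olefin cyclisation terminated by an enol acetate (the classical dihydrocarvone enol acetate → camphor annulation), in which Markovnikov protonation of the isopropenyl group gives a tertiary cation that is captured by the methyl-bearing enol carbon through a boat transition state, so the C1–C7 bridge can only form cis to C4 (fixing 1R) and the trans dithianyl group is forced endo at C6.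

Step 3
Reactants: 6 (1R,4R,6R)-6-(1,3-dithian-2-yl)-1,7,7-trimethylbicyclo[2.2.1]heptan-2-one
Product: 7 (1R,2R,4R)-1,7,7-trimethyl-6-oxobicyclo[2.2.1]heptane-2-carbaldehyde (6-endo-formylcamphor)
Conditions: MeI, CaCO3, MeCN/H2O (9:1), 45 °C
Reagents that add atoms: water, O
Why: Dithiane unmasking by S-methylation and hydrolysis under buffered conditions that leave the hindered ketone untouched; the centre alpha to the aldehyde can epimerise, but endo is the thermodynamically preferred configuration because an exo group clashes with the syn C7 methyl.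

Step 4
Reactants: 7 (1R,2R,4R)-1,7,7-trimethyl-6-oxobicyclo[2.2.1]heptane-2-carbaldehyde; 8 phloroglucinol
Product: 10 bornane-fused dihydroxybenzoxepine (bornane descriptors 1R,2S,4R,6S; C2-endo oxygen is the aryl ether oxygen; C6-endo CH2 is bonded to the neighbouring aromatic carbon; the remaining two ring oxygens are free OH), via triphenol ketone 9 (not isolated)
Conditions: 8 (3 equiv), Et3SiH (6 equiv), TFA/CH2Cl2 (1:3), 0 °C → rt; then TfOH (10 mol %), 0 °C
Reagents that add atoms: none
Why: Reductive Friedel–Crafts alkylation (hydroxyalkylation of phloroglucinol, ionisation to the protonated o-quinone methide, hydride transfer from silane) followed in the same pot by silane reductive etherification, in which one of the two equivalent ortho phenols adds to the C2 ketone from the endo face (the only face the C6-endo tether reaches) and the oxocarbenium ion is reduced from the exo face, setting C2 as 2S with oxygen endo.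

Step 5
Reactants: 10 bornane-fused dihydroxybenzoxepine; 11 3-methylbutanoyl chloride (isovaleryl chloride)
Product: 12 bornane-fused benzoxepine carrying the 3-methylbutanoyl group on the aromatic carbon between the two free OH groups (bornane descriptors 1R,2S,4R,6S)
Conditions: TiCl4 (2.5 equiv), CH2Cl2, −10 °C → rt
Reagents that add atoms: none
Why: Friedel–Crafts C-acylation through the titanium bis-phenoxide, which favours the carbon that is ortho to both phenoxide oxygens and less hindered than the carbon flanked by the bornyl ether, and gives a doubly chelated aryl ketone; no stereocentre is touched.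

Step 6
Reactants: 12 acylated bornane-fused benzoxepine
Product: 13 target CNP0246493.1 (bornane descriptors 1R,2S,4R,6S)
Conditions: POCl3, DMF, EtOAc, 0 °C → rt; then H2O, 50 °C
Reagents that add atoms: N,N-dimethylformamide, CN(C)C=O; water, O
Why: Vilsmeier–Haack formylation at the only remaining aromatic CH, which lies between the ether oxygen and a free OH as the target requires, under conditions mild enough for the secondary alkyl aryl ether and with no stereocentre involved.

**Compound list**
1 | 1,3-dithiane | C1CSCSC1 | starting material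
2 | (R)-(−)-carvone | CC1=CC[C@H](CC1=O)C(C)=C | starting material
3 | 2-lithio-1,3-dithiane | [Li]C1SCCCS1 | intermediate (not isolated)
4 | lithium (3R,5R)-3-(1,3-dithian-2-yl)-2-methyl-5-(prop-1-en-2-yl)cyclohex-1-en-1-olate | [Li]OC1=C(C)[C@H](C2SCCCS2)C[C@H](C1)C(C)=C | intermediate (not isolated)
5 | (3R,5R)-3-(1,3-dithian-2-yl)-2-methyl-5-(prop-1-en-2-yl)cyclohex-1-en-1-yl acetate | CC(=O)OC1=C(C)[C@H](C2SCCCS2)C[C@H](C1)C(C)=C | intermediate
6 | (1R,4R,6R)-6-(1,3-dithian-2-yl)-1,7,7-trimethylbicyclo[2.2.1]heptan-2-one | S1CCCSC1[C@@H]2C[C@@H]3CC(=O)[C@@]2(C)C3(C)C | intermediate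
7 | (1R,2R,4R)-1,7,7-trimethyl-6-oxobicyclo[2.2.1]heptane-2-carbaldehyde | O=C[C@@H]1C[C@@H]2CC(=O)[C@@]1(C)C2(C)C | intermediate
8 | phloroglucinol | Oc1cc(O)cc(O)c1 | starting material
9 | (1R,4R,6S)-1,7,7-trimethyl-6-[(2,4,6-trihydroxyphenyl)methyl]bicyclo[2.2.1]heptan-2-one | Oc1cc(O)c(c(O)c1)C[C@@H]1C[C@@H]3CC(=O)[C@@]1(C)C3(C)C | intermediate (not isolated)
10 | bornane-fused dihydroxybenzoxepine (1R,2S,4R,6S; 2-endo-O, 6-endo-CH2) | c1c(O)cc2c(c1O)C[C@@H]1C[C@@H]3C[C@H](O2)[C@@]1(C)C3(C)C | intermediate
11 | 3-methylbutanoyl chloride | CC(C)CC(Cl)=O | starting material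
12 | 10 with 3-methylbutanoyl on the aromatic carbon between the two OH groups | CC(C)CC(=O)c1c(O)cc2c(c1O)C[C@@H]1C[C@@H]3C[C@H](O2)[C@@]1(C)C3(C)C | intermediate
13 | CNP0246493.1 | CC(C)CC(=O)c1c(O)c(C=O)c2c(c1O)C[C@@H]1C[C@@H]3C[C@H](O2)[C@@]1(C)C3(C)C | target

**Step count and risks**
Total steps: 6. Longest linear sequence: 6 (1 and 2 → 13).

Most likely to fail, first: step 4. The protonated o-quinone methide may be intercepted by a second phloroglucinol, and the strained oxocarbenium ion at C2 may form slowly. The fallback sets out from 7 and comes back to the route at 9. Reductive Friedel–Crafts alkylation of 1,3,5-trimethoxybenzene with 7 (Et3SiH, TFA) gives (1R,4R,6S)-1,7,7-trimethyl-6-[(2,4,6-trimethoxyphenyl)methyl]bicyclo[2.2.1]heptan-2-one F4, whose flanking methoxy groups block a second arylation. BBr3 demethylation then gives 9 as an isolated compound, and the ring is closed to 10 in a separate reductive etherification (Et3SiH, TMSOTf, low temperature).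

Second: step 2. The dithiane C–H can act as a hydride donor toward the tertiary cation, and sulfur can tie up BF3. The fallback sets out from 2 and comes back at 7, using a formyl anion equivalent that is inert to cations.
- Michael addition of nitromethane to 2 (DBU) gives (3R,5R)-2-methyl-3-(nitromethyl)-5-(prop-1-en-2-yl)cyclohexan-1-one F1, again trans.
- Isopropenyl acetate with TsOH gives the more substituted enol acetate (3R,5R)-2-methyl-3-(nitromethyl)-5-(prop-1-en-2-yl)cyclohex-1-en-1-yl acetate F2.
- BF3·OEt2 cyclisation gives (1R,4R,6R)-1,7,7-trimethyl-6-(nitromethyl)bicyclo[2.2.1]heptan-2-one F3.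
- A Nef reaction (NaOMe, then cold aqueous H2SO4) gives 7.

Third: step 5. The acyl group may enter next to the ether oxygen, or TiCl4 may ionise the bornyl aryl ether. The fallback sets out from 8 and comes back at 12, installing the acyl group before the ether exists.
- Friedel–Crafts acylation of 8 with 11 (AlCl3) gives 3-methyl-1-(2,4,6-trihydroxyphenyl)butan-1-one F5.
- Reductive alkylation of F5 with 7 (Hantzsch ester, catalytic L-proline) gives (1R,4R,6S)-6-{[2,4,6-trihydroxy-3-(3-methylbutanoyl)phenyl]methyl}-1,7,7-trimethylbicyclo[2.2.1]heptan-2-one F6.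
- Reductive etherification (Et3SiH, TMSOTf, −40 °C) closes the ring through the non-chelated OH para to the acyl group and gives 12. The chelated aryl ketone is the slower carbonyl, but its over-reduction is the residual risk of this fallback.

**Further compounds**
F1 | step 2 | (3R,5R)-2-methyl-3-(nitromethyl)-5-(prop-1-en-2-yl)cyclohexan-1-one (C2 epimers) | O=C1C(C)[C@H](C[N+](=O)[O-])C[C@H](C1)C(C)=C
F2 | step 2 | (3R,5R)-2-methyl-3-(nitromethyl)-5-(prop-1-en-2-yl)cyclohex-1-en-1-yl acetate | CC(=O)OC1=C(C)[C@H](C[N+](=O)[O-])C[C@H](C1)C(C)=C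
F3 | step 2 | (1R,4R,6R)-1,7,7-trimethyl-6-(nitromethyl)bicyclo[2.2.1]heptan-2-one | [O-][N+](=O)C[C@@H]1C[C@@H]2CC(=O)[C@@]1(C)C2(C)C
F4 | step 4 | (1R,4R,6S)-1,7,7-trimethyl-6-[(2,4,6-trimethoxyphenyl)methyl]bicyclo[2.2.1]heptan-2-one | COc1cc(OC)c(c(OC)c1)C[C@@H]1C[C@@H]3CC(=O)[C@@]1(C)C3(C)C
F5 | step 5 | 3-methyl-1-(2,4,6-trihydroxyphenyl)butan-1-one | CC(C)CC(=O)c1c(O)cc(O)cc1O
F6 | step 5 | (1R,4R,6S)-6-{[2,4,6-trihydroxy-3-(3-methylbutanoyl)phenyl]methyl}-1,7,7-trimethylbicyclo[2.2.1]heptan-2-one | CC(C)CC(=O)c1c(O)cc(O)c(C[C@@H]2C[C@@H]3CC(=O)[C@@]2(C)C3(C)C)c1O
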